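## The problem

The target consists of two trans-fused 1-benzoxepine bicycles joined by a CH2–CH2 bridge between their tetrasubstituted ring alkenes. Ring A is the oxepane carrying the carbinol and sits on cyclohexene ring B; ring D is the oxepan-3-one and sits on cyclohexene ring C. Each half has a quaternary C–CH3 next to the ring-fusion CH–O, with the methyl cis to the oxygen and the oxepane CH2 trans to it. Ring A adds the fifth stereocentre, the (R)-carbinol beside the O–CMe2 carbon. Read atom by atom, the two halves have the same constitution and the same absolute configuration at both fusion carbons; they differ only at C3 of the oxepane (ketone in ring D, alcohol in ring A), so one bicyclic intermediate can serve twice. The hard bonds are the tertiary O–CMe2 ether to a neopentyl secondary oxygen and the trans relation between that oxygen and the CH2 on the quaternary carbon. Hydride reduction of a 2-allyl-2-methyl-1,3-dione is expected to enter anti to the larger allyl group and set the wrong (cis) relation, so the oxygen stereocentre should be made first and used to direct the C–allyl bond; the fusion centres and a chiral catalyst can then control the ring A carbinol. The ring D ketone (enolisable CH2, incompatible with boranes and organolithiums), the enol triflates (nucleophilic base) and the tertiary ether and tetrasubstituted alkenes (strong acid) limit the reagents. In ring D the C4 methylene and the C3 carbonyl lie between the C5 methylene on the quaternary C5a and the O–CMe2 carbon C2. C3=C4 can therefore be built as the double bond of a cyclic silyl enol ether from an allyl group on C5a and the silyl enol ether of an α-alkoxy methyl ketone.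

## Retrosynthesis

**Bridge.** The bond between C6 of ring C and the bridge CH2 is cut, giving the keto enol triflate 17 and the alkylborane 21, which comes from diene 20. Cutting the central CH2–CH2 bond would need an sp3–sp3 coupling of two hindered homoallylic partners, and a two-carbon linchpin coupled twice would give statistical mixtures because the halves differ. The chosen cut gives two bicycles that differ only at C3. The forward step is a B-alkyl Suzuki–Miyaura coupling on a hindered tetrasubstituted triflate in the presence of a ketone and a free hydroxyl.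

**Ring A/B partner.** Diene 20 is traced to triflate 18 by cutting the ring–vinyl bond (Stille coupling with stannane 19), and 18 to ketone 17 by removing the carbinol hydrogen. The ketone is differentiated before the coupling because afterwards only the ring D carbonyl should remain; reducing one of two nearly identical ketones in the coupled product would not be selective. The borane is placed on the alcohol half because 9-BBN would attack the ketone. The forward reduction must give the (R)-carbinol.

**Ring D (key cut).** Ketone 17 is the desilylated form of the cyclic silyl enol ether 16, and the C3=C4 bond of 16 is cut by retro-metathesis to the allyl/silyl enol ether 15. The alternative C–O closures onto the tertiary carbon or the neopentyl fusion carbon are the hardest bonds in the ring, and closing at C4–C5 would need an SN2 reaction at a neopentyl carbon. The metathesis cut leaves an open chain in which every stereocentre is already present. The forward reaction must load ruthenium on the allyl group and close onto a hindered 1,1-disubstituted enol ether.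

**Tertiary ether.** Enol ether 15 comes from methyl ketone 14, 14 from terminal alkyne 13 by hydration, and 13 from alcohol 9 and 2-methylbut-3-yn-2-ol 10 by cutting the O–CMe2 bond. A Williamson reaction at a tertiary carbon is not available, so the bond is made under SN1 conditions through the cobalt-stabilised propargylic cation (complexes 11 and 12). This is done after all strong-base steps on ring C, so the terminal alkyne never meets an amide base. The forward reaction must etherify a hindered secondary alcohol without touching the ring stereocentre.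

**Ring C alkene.** Alcohol 9 comes from silyl ether 8, whose enol triflate is cut back to the 6-methyl ketone 7 and then to ketone 6 (C–CH3 bond). The ketone has one enolisable side, so methylation and triflation have no regiochemical choice. The triflate also serves as the spectator group through the metathesis and as the coupling handle for both halves.

**Quaternary centre.** Ketone 6 is cut at the C2–allyl bond by a retro-Claisen rearrangement to allyl enol ether 5, which comes from allylic alcohol 4, vinylogous ester 3, and finally 2-methylcyclohexane-1,3-dione 1 and allyl alcohol 2. The more obvious order, C-allylation of 1 followed by reduction of one carbonyl, is expected to place the hydroxyl cis to the allyl group and lead to the cis-fused series. Setting the carbinol first and delivering the allyl group anti to the silyloxy group builds the trans relation in. The forward sequence needs an enantioselective 1,2-reduction of 3 and a face-selective [3,3] shift.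

## Roads not taken

**Alternative 1: double Birch reductive methylation.** The cut is at both quaternary C–CH3 bonds of a bis(cyclohexadiene) A1, made from the C2-symmetric bibenzyl bis(2-methoxybenzamide) A2 (auxiliary enantiomer matched to the required configuration of A1) with Li in NH3 and MeI.
- Merits: both quaternary centres, both tetrasubstituted alkenes and the bridge arise in one flask from an aromatic precursor, with a proven chiral-amide control element. A1 is reached in fewer steps than the chosen route needs for 17, and in this respect it is better.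
- Weak points: each quaternary carbon carries a hindered tertiary amide that must become the oxepane CH2, which needs excision and homologation twice. The enol ethers give ketones whose reduction must place oxygen cis to methyl. Both oxepanes and both tertiary ethers are still to be made, and the symmetric ends must be differentiated late into ketone and alcohol.
- Comparison: the chosen plan answers with 17, which already contains the oxepane, the tertiary ether and both fusion centres, serves both halves, and is differentiated before the coupling.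

**Alternative 2: furanone [2+2] photocycloaddition and cyclobutane opening.** The cut is at two bonds of a cyclobutane: irradiation of the 5-alkenyl furanone A4 gives the tricyclic photoadduct A3, and cleavage of the bond shared by furanone and cyclobutane expands it to the oxepanone.
- Merits: the O–CMe2–C=O unit is present from the start in the furanone, so the hardest ether bond costs nothing. Ring C, the quaternary centre and the ring D carbons arise in one step. In this respect it is shorter and better than the Nicholas/hydration/silylation sequence used here.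
- Weak points: the ring-fusion hydrogen is introduced during reductive fragmentation at an α-oxy radical or anion, with no clear element enforcing the trans fusion. Facial control of the cycloaddition rests on one remote silyloxy group, straight versus crossed addition is open, and the photochemistry must be scaled. Ring C still needs the ketone, methylation and triflation steps.
- Comparison: the chosen plan fixes the fusion stereochemistry by a Claisen shift before ring D exists and uses no radical quench.

**Alternative 3: transannular Prins closure.** The cut is at the fusion C–C bond: a Lewis acid ionises the eleven-membered α-acetoxy ether A6, the alkene attacks the oxocarbenium ion across the ring, and proton loss gives the ring A/B bicycle A5.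
- Merits: both rings and both fusion centres form in one step, and ring A arrives at the alcohol oxidation level with the carbinol already set. The chosen route needs a reduction for that, so on this point the alternative is better.
- Weak points: the macrocycle with a geometrically defined tetrasubstituted alkene, the tertiary ether and the acetal must be assembled first, so the ether problem is only moved. The stereochemical outcome depends on macrocycle conformation and alkene geometry, and the site of proton loss is not secured. Ring C/D would need a second, different sequence.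
- Comparison: the chosen plan has a longer linear sequence to the bicycle but each stereocentre is set by a separate, analysable step, and the same bicycle is used twice.

Key step: step 11

## Route

Remarks on the chemistry:
- Compound 7 is carried as a mixture of C6 epimers; that carbon becomes sp2 in step 6.
- Borane 21 is drawn with a free hydroxyl; any borinate formed at that oxygen should be cleaved by the aqueous base of the coupling.

Step 1
Reactants: 1 2-methylcyclohexane-1,3-dione; 2 prop-2-en-1-ol (allyl alcohol)
Product: 3 2-methyl-3-(prop-2-en-1-yloxy)cyclohex-2-en-1-one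
Conditions: p-TsOH·H2O (cat.), benzene, reflux, Dean–Stark
Reagents that add atoms: none
Why: Acid-catalysed vinylogous ester formation from the enolised 1,3-dione with azeotropic removal of water; at 80 °C the allyl vinyl ether should not yet rearrange.

Step 2
Reactants: 3 2-methyl-3-(prop-2-en-1-yloxy)cyclohex-2-en-1-one
Product: 4 (1S)-2-methyl-3-(prop-2-en-1-yloxy)cyclohex-2-en-1-ol
Conditions: (R)-2-methyl-CBS-oxazaborolidine (0.2 equiv), catecholborane (1.5 equiv), toluene, −78 → −40 °C; 1 M NaOH work-up
Reagents that add atoms: none
Why: Corey–Bakshi–Shibata reduction of an α-substituted cyclic enone; the methyl-bearing alkene carbon acts as the large group and the ring CH2 as the small one, so the (R)-catalyst should give the (S)-carbinol. Catecholborane leaves the allyl alkene alone and the basic work-up protects the acid-labile 3-alkoxy allylic alcohol.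

Step 3
Reactants: 4 (1S)-2-methyl-3-(prop-2-en-1-yloxy)cyclohex-2-en-1-ol
Product: 5 tert-butyl(dimethyl){[(1S)-2-methyl-3-(prop-2-en-1-yloxy)cyclohex-2-en-1-yl]oxy}silane
Conditions: TBSCl, imidazole, DMF, 0 °C → rt
Reagents that add atoms: tert-butyldimethylsilyl chloride, CC(C)(C)[Si](C)(C)Cl
Why: Standard silylation under non-acidic conditions; the bulky silyloxy group protects the alcohol and becomes the control element of the next step.

Step 4
Reactants: 5 tert-butyl(dimethyl){[(1S)-2-methyl-3-(prop-2-en-1-yloxy)cyclohex-2-en-1-yl]oxy}silane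
Product: 6 (2R,3S)-3-[(tert-butyldimethylsilyl)oxy]-2-methyl-2-(prop-2-en-1-yl)cyclohexan-1-one (allyl trans to the silyloxy group, methyl cis)
Conditions: o-xylene, 170 °C, sealed tube, base-washed glass
Reagents that add atoms: none
Why: Thermal Claisen rearrangement of an allyl vinyl ether; A(1,2) strain with the C2 methyl holds the silyloxy group pseudoaxial, so the chair transition state should deliver the allyl group to the opposite face of C2. This sets the (2R) quaternary centre from the (S)-carbinol with allyl trans to oxygen.

Step 5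
Reactants: 6 (2R,3S)-3-[(tert-butyldimethylsilyl)oxy]-2-methyl-2-(prop-2-en-1-yl)cyclohexan-1-one
Product: 7 (2R,3S)-3-[(tert-butyldimethylsilyl)oxy]-2,6-dimethyl-2-(prop-2-en-1-yl)cyclohexan-1-one (C6 epimers)
Conditions: LiN(i-Pr)2, THF, −78 °C; MeI, −78 → −30 °C
Reagents that add atoms: iodomethane, CI
Why: Enolate alkylation; only C6 can be deprotonated because C2 is quaternary, and the silyloxy group is not β to the enolate carbon, so elimination is not possible.

Step 6
Reactants: 7 (2R,3S)-3-[(tert-butyldimethylsilyl)oxy]-2,6-dimethyl-2-(prop-2-en-1-yl)cyclohexan-1-one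
Product: 8 (5S,6R)-5-[(tert-butyldimethylsilyl)oxy]-2,6-dimethyl-6-(prop-2-en-1-yl)cyclohex-1-en-1-yl trifluoromethanesulfonate
Conditions: KN(SiMe3)2, THF, −78 → 0 °C; PhNTf2, −78 → 0 °C
Reagents that add atoms: N-phenylbis(trifluoromethanesulfonimide), O=S(=O)(N(c1ccccc1)S(=O)(=O)C(F)(F)F)C(F)(F)F
Why: Enol triflate formation from the only possible enolate, as is routine for 2,2,6-trisubstituted cyclohexanones; both C6 epimers converge.

Step 7
Reactants: 8 (5S,6R)-5-[(tert-butyldimethylsilyl)oxy]-2,6-dimethyl-6-(prop-2-en-1-yl)cyclohex-1-en-1-yl trifluoromethanesulfonate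
Product: 9 (5S,6R)-5-hydroxy-2,6-dimethyl-6-(prop-2-en-1-yl)cyclohex-1-en-1-yl trifluoromethanesulfonate
Conditions: HF (48 % aq.), MeCN, rt
Reagents that add atoms: none
Why: Acidic fluoride cleavage of the silyl ether; the enol triflate and the allyl group are stable to aqueous HF.

Step 8
Reactants: 9 (5S,6R)-5-hydroxy-2,6-dimethyl-6-(prop-2-en-1-yl)cyclohex-1-en-1-yl trifluoromethanesulfonate; 10 2-methylbut-3-yn-2-ol
Product: 13 (5S,6R)-2,6-dimethyl-5-[(2-methylbut-3-yn-2-yl)oxy]-6-(prop-2-en-1-yl)cyclohex-1-en-1-yl trifluoromethanesulfonate, via cobalt-complexed alkynol 11 (not isolated), via cobalt-complexed propargylic ether 12 (not isolated)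
Conditions: 10 (3 equiv), Co2(CO)8, CH2Cl2, rt; then 9, BF3·OEt2, −20 → 0 °C; then (NH4)2Ce(NO3)6, acetone, 0 °C
Reagents that add atoms: none
Why: Nicholas reaction; BF3 ionises the Co2(CO)6-complexed tertiary propargylic alcohol to a stabilised cation that the hindered secondary alcohol captures under SN1 conditions, with the ring C–O bond and its configuration untouched. Oxidation with tetravalent cerium then releases the alkyne.

Step 9
Reactants: 13 (5S,6R)-2,6-dimethyl-5-[(2-methylbut-3-yn-2-yl)oxy]-6-(prop-2-en-1-yl)cyclohex-1-en-1-yl trifluoromethanesulfonate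
Product: 14 (5S,6R)-2,6-dimethyl-5-[(2-methyl-3-oxobutan-2-yl)oxy]-6-(prop-2-en-1-yl)cyclohex-1-en-1-yl trifluoromethanesulfonate
Conditions: (Ph3P)AuNTf2 (3 mol %), 1,4-dioxane/H2O 4:1, 60 °C
Reagents that add atoms: water, O
Why: Gold-catalysed Markovnikov hydration of a terminal alkyne to the methyl ketone; monovalent gold activates the alkyne in preference to the allyl and enol triflate alkenes.

Step 10
Reactants: 14 (5S,6R)-2,6-dimethyl-5-[(2-methyl-3-oxobutan-2-yl)oxy]-6-(prop-2-en-1-yl)cyclohex-1-en-1-yl trifluoromethanesulfonate
Product: 15 (5S,6R)-5-({3-[(tert-butyldimethylsilyl)oxy]-2-methylbut-3-en-2-yl}oxy)-2,6-dimethyl-6-(prop-2-en-1-yl)cyclohex-1-en-1-yl trifluoromethanesulfonate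
Conditions: TBSOTf, Et3N, CH2Cl2, −78 → 0 °C
Reagents that add atoms: tert-butyldimethylsilyl trifluoromethanesulfonate, CC(C)(C)[Si](C)(C)OS(=O)(=O)C(F)(F)F
Why: Soft enolisation and O-silylation; the ketone can enolise only toward its methyl group because the other α-carbon is quaternary, so a single 2-silyloxy-1-alkene should form.

Step 11
Reactants: 15 (5S,6R)-5-({3-[(tert-butyldimethylsilyl)oxy]-2-methylbut-3-en-2-yl}oxy)-2,6-dimethyl-6-(prop-2-en-1-yl)cyclohex-1-en-1-yl trifluoromethanesulfonate
Product: 16 (5aR,9aS)-3-[(tert-butyldimethylsilyl)oxy]-2,2,5a,7-tetramethyl-2,5,5a,8,9,9a-hexahydro-1-benzoxepin-6-yl trifluoromethanesulfonate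
Conditions: second-generation Grubbs catalyst (10 mol %), 1,4-benzoquinone (10 mol %), toluene (0.005 M), 80 °C, Ar sparge
Reagents that add atoms: none
Why: The ruthenium benzylidene should exchange onto the monosubstituted allyl alkene, the only unhindered olefin in 15. The resulting alkylidene adds [2+2] to the 1,1-disubstituted silyl enol ether with ruthenium on the CH2 terminus, and cycloreversion forms the C=C bond between the allylic CH and the silyloxy-bearing carbon while the methylidene leaves as ethylene. The closest known reaction type is ring-closing metathesis of silyl and alkyl enol ethers with terminal alkenes to cyclic enol ethers, oxepenes included. The seven-membered ring D closes by metathesis of a 1,8-diene, helped by the gem-dimethyl group, the quaternary carbon and the trans placement of the two arms on ring C. No stereocentre forms and the two existing ones are remote from the reacting carbons. The step needs initiation at the allyl group; the enol ether is too hindered to load first, the tetrasubstituted enol triflate alkene is inert, and benzoquinone should suppress hydride-induced migration of the allyl double bond. The product is the ring D ketone in masked form with its regiochemistry fixed.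

Step 12
Reactants: 16 (5aR,9aS)-3-[(tert-butyldimethylsilyl)oxy]-2,2,5a,7-tetramethyl-2,5,5a,8,9,9a-hexahydro-1-benzoxepin-6-yl trifluoromethanesulfonate
Product: 17 (5aR,9aS)-2,2,5a,7-tetramethyl-3-oxo-2,3,4,5,5a,8,9,9a-octahydro-1-benzoxepin-6-yl trifluoromethanesulfonate
Conditions: Bu4NF, AcOH, THF, 0 °C
Reagents that add atoms: none
Why: Fluoride-induced cleavage of the silyl enol ether with protonation at C4 gives the ketone; the acetic acid buffer keeps the enol triflate intact.

Step 13
Reactants: 17 (5aR,9aS)-2,2,5a,7-tetramethyl-3-oxo-2,3,4,5,5a,8,9,9a-octahydro-1-benzoxepin-6-yl trifluoromethanesulfonate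
Product: 18 (3R,5aR,9aS)-3-hydroxy-2,2,5a,7-tetramethyl-2,3,4,5,5a,8,9,9a-octahydro-1-benzoxepin-6-yl trifluoromethanesulfonate
Conditions: (S)-2-methyl-CBS-oxazaborolidine (0.5 equiv), BH3·SMe2, THF, −20 °C; MeOH quench
Reagents that add atoms: none
Why: Corey–Bakshi–Shibata reduction; the O-bearing quaternary C2 is the large group and the C4 methylene the small one, so the (S)-catalyst should give the (R)-carbinol. The same face, opposite the angular methyl, is also the expected substrate preference, and no alkene in 17 is reactive toward borane.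

Step 14
Reactants: 18 (3R,5aR,9aS)-3-hydroxy-2,2,5a,7-tetramethyl-2,3,4,5,5a,8,9,9a-octahydro-1-benzoxepin-6-yl trifluoromethanesulfonate; 19 tributyl(ethenyl)stannane
Product: 20 (3R,5aS,9aS)-6-ethenyl-2,2,5a,7-tetramethyl-2,3,4,5,5a,8,9,9a-octahydro-1-benzoxepin-3-ol
Conditions: Pd(PPh3)4 (5 mol %), LiCl (3 equiv), THF, 65 °C
Reagents that add atoms: none
Why: Stille coupling of an enol triflate with a vinylstannane; zerovalent palladium inserts into the C–OTf bond and chloride assists transmetallation. The free hydroxyl is tolerated.

Step 15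
Reactants: 20 (3R,5aS,9aS)-6-ethenyl-2,2,5a,7-tetramethyl-2,3,4,5,5a,8,9,9a-octahydro-1-benzoxepin-3-ol; 17 (5aR,9aS)-2,2,5a,7-tetramethyl-3-oxo-2,3,4,5,5a,8,9,9a-octahydro-1-benzoxepin-6-yl trifluoromethanesulfonate
Product: 22 target, via B-alkyl-9-BBN borane 21 (not isolated)
Conditions: 9-BBN (2.5 equiv), THF, 0 °C → rt; then 3 M aq. K3PO4; then 17, PdCl2(dppf) (10 mol %), AsPh3 (20 mol %), DMF, 50 °C
Reagents that add atoms: none
Why: 9-BBN should hydroborate only the terminal vinyl carbon of the hindered diene (the tetrasubstituted alkene is inert), and aqueous base destroys excess B–H before the ketone partner is added. B-alkyl Suzuki–Miyaura coupling then joins the primary alkylborane to the enol triflate, with the ring D ketone and the free carbinol tolerated; no stereocentre is touched.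

## Compound list

1 | 2-methylcyclohexane-1,3-dione | CC1C(=O)CCCC1=O | starting material
2 | prop-2-en-1-ol (allyl alcohol) | C=CCO | starting material
3 | 2-methyl-3-(prop-2-en-1-yloxy)cyclohex-2-en-1-one | CC1=C(OCC=C)CCCC1=O | intermediate
4 | (1S)-2-methyl-3-(prop-2-en-1-yloxy)cyclohex-2-en-1-ol | CC1=C(OCC=C)CCC[C@@H]1O | intermediate
5 | tert-butyl(dimethyl){[(1S)-2-methyl-3-(prop-2-en-1-yloxy)cyclohex-2-en-1-yl]oxy}silane | CC1=C(OCC=C)CCC[C@@H]1O[Si](C)(C)C(C)(C)C | intermediate
6 | (2R,3S)-3-[(tert-butyldimethylsilyl)oxy]-2-methyl-2-(prop-2-en-1-yl)cyclohexan-1-one | O=C1[C@](C)(CC=C)[C@@H](O[Si](C)(C)C(C)(C)C)CCC1 | intermediate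
7 | (2R,3S)-3-[(tert-butyldimethylsilyl)oxy]-2,6-dimethyl-2-(prop-2-en-1-yl)cyclohexan-1-one, C6 epimers | O=C1[C@](C)(CC=C)[C@@H](O[Si](C)(C)C(C)(C)C)CCC1C | intermediate
8 | (5S,6R)-5-[(tert-butyldimethylsilyl)oxy]-2,6-dimethyl-6-(prop-2-en-1-yl)cyclohex-1-en-1-yl trifluoromethanesulfonate | CC1=C(OS(=O)(=O)C(F)(F)F)[C@](C)(CC=C)[C@@H](O[Si](C)(C)C(C)(C)C)CC1 | intermediate
9 | (5S,6R)-5-hydroxy-2,6-dimethyl-6-(prop-2-en-1-yl)cyclohex-1-en-1-yl trifluoromethanesulfonate | CC1=C(OS(=O)(=O)C(F)(F)F)[C@](C)(CC=C)[C@@H](O)CC1 | intermediate
10 | 2-methylbut-3-yn-2-ol | CC(C)(O)C#C | starting material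
11 | hexacarbonyl(μ-2-methylbut-3-yn-2-ol)dicobalt, the Co2(CO)6 complex of 10 | CC(C)(O)C12[CH]3[Co]1(=C=O)(=C=O)(=C=O)[Co]23(=C=O)(=C=O)=C=O | intermediate (not isolated)
12 | Co2(CO)6 complex of propargylic ether 13 | CC1=C(OS(=O)(=O)C(F)(F)F)[C@](C)(CC=C)[C@@H](OC(C)(C)C23[CH]4[Co]2(=C=O)(=C=O)(=C=O)[Co]34(=C=O)(=C=O)=C=O)CC1 | intermediate (not isolated)
13 | (5S,6R)-2,6-dimethyl-5-[(2-methylbut-3-yn-2-yl)oxy]-6-(prop-2-en-1-yl)cyclohex-1-en-1-yl trifluoromethanesulfonate | CC1=C(OS(=O)(=O)C(F)(F)F)[C@](C)(CC=C)[C@@H](OC(C)(C)C#C)CC1 | intermediate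
14 | (5S,6R)-2,6-dimethyl-5-[(2-methyl-3-oxobutan-2-yl)oxy]-6-(prop-2-en-1-yl)cyclohex-1-en-1-yl trifluoromethanesulfonate | CC1=C(OS(=O)(=O)C(F)(F)F)[C@](C)(CC=C)[C@@H](OC(C)(C)C(C)=O)CC1 | intermediate
15 | (5S,6R)-5-({3-[(tert-butyldimethylsilyl)oxy]-2-methylbut-3-en-2-yl}oxy)-2,6-dimethyl-6-(prop-2-en-1-yl)cyclohex-1-en-1-yl trifluoromethanesulfonate | CC1=C(OS(=O)(=O)C(F)(F)F)[C@](C)(CC=C)[C@@H](OC(C)(C)C(=C)O[Si](C)(C)C(C)(C)C)CC1 | intermediate (key-step precursor)
16 | (5aR,9aS)-3-[(tert-butyldimethylsilyl)oxy]-2,2,5a,7-tetramethyl-2,5,5a,8,9,9a-hexahydro-1-benzoxepin-6-yl trifluoromethanesulfonate | CC1=C(OS(=O)(=O)C(F)(F)F)[C@]2(C)CC=C(O[Si](C)(C)C(C)(C)C)C(C)(C)O[C@H]2CC1 | intermediate (key-step product)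
17 | (5aR,9aS)-2,2,5a,7-tetramethyl-3-oxo-2,3,4,5,5a,8,9,9a-octahydro-1-benzoxepin-6-yl trifluoromethanesulfonate | CC1=C(OS(=O)(=O)C(F)(F)F)[C@]2(C)CCC(=O)C(C)(C)O[C@H]2CC1 | intermediate
18 | (3R,5aR,9aS)-3-hydroxy-2,2,5a,7-tetramethyl-2,3,4,5,5a,8,9,9a-octahydro-1-benzoxepin-6-yl trifluoromethanesulfonate | CC1=C(OS(=O)(=O)C(F)(F)F)[C@]2(C)CC[C@@H](O)C(C)(C)O[C@H]2CC1 | intermediate
19 | tributyl(ethenyl)stannane | C=C[Sn](CCCC)(CCCC)CCCC | starting material
20 | (3R,5aS,9aS)-6-ethenyl-2,2,5a,7-tetramethyl-2,3,4,5,5a,8,9,9a-octahydro-1-benzoxepin-3-ol | CC1=C(C=C)[C@]2(C)CC[C@@H](O)C(C)(C)O[C@H]2CC1 | intermediate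
21 | (3R,5aS,9aS)-6-[2-(9-borabicyclo[3.3.1]nonan-9-yl)ethyl]-2,2,5a,7-tetramethyl-2,3,4,5,5a,8,9,9a-octahydro-1-benzoxepin-3-ol | CC1=C(CCB2C3CCCC2CCC3)[C@]2(C)CC[C@@H](O)C(C)(C)O[C@H]2CC1 | intermediate (not isolated)
22 | target | CC1=C(CCC2=C(C)CC[C@@H]3OC(C)(C)[C@H](O)CC[C@@]23C)[C@]2(C)CCC(=O)C(C)(C)O[C@H]2CC1 | target

## Step count and risks

Total: 15 steps. Longest linear sequence: 15 steps (1 → 22); ketone 17 is used a second time as the coupling partner in step 15.

**Step 11 (key step).** The ruthenium alkylidene on the allyl arm may fail to engage the hindered, electron-rich 1,1-disubstituted silyl enol ether, so that migration of the allyl double bond or intermolecular dimerisation takes over. The fallback closes ring D by an aldol condensation and sets out from 14. Isomerisation of the allyl group with (Ph3P)3Ru(CO)(Cl)H in toluene should give the prop-1-enyl ketone (5S,6R)-2,6-dimethyl-5-[(2-methyl-3-oxobutan-2-yl)oxy]-6-(prop-1-en-1-yl)cyclohex-1-en-1-yl trifluoromethanesulfonate F1. Cleavage with OsO4 (cat.)/NaIO4/2,6-lutidine should give the non-enolisable neopentyl aldehyde (5S,6R)-6-formyl-2,6-dimethyl-5-[(2-methyl-3-oxobutan-2-yl)oxy]cyclohex-1-en-1-yl trifluoromethanesulfonate F2. Its only enolisable position is the ketone methyl, so pyrrolidinium acetate in toluene should close the seven-membered enone (5aR,9aS)-2,2,5a,7-tetramethyl-3-oxo-2,3,5a,8,9,9a-hexahydro-1-benzoxepin-6-yl trifluoromethanesulfonate F3. Conjugate reduction with [(Ph3P)CuH]6 returns to the route at 17.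

**Step 2.** Slow hydride transfer to the electron-rich vinylogous ester carbonyl may erode enantioselectivity through uncatalysed background reduction, and the 3-alkoxy allylic alcohol may ionise during work-up. The fallback is a resolution and sets out from 3. Luche reduction (NaBH4, CeCl3·7H2O, MeOH, −40 °C) should give racemic 2-methyl-3-(prop-2-en-1-yloxy)cyclohex-2-en-1-ol F4. Candida antarctica lipase B with vinyl acetate in hexane should acetylate the (R)-enantiomer to (1R)-2-methyl-3-(prop-2-en-1-yloxy)cyclohex-2-en-1-yl acetate F5 and leave the (S)-alcohol, which is 4.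

**Step 4.** Facial selectivity in the [3,3] shift may be poor if the silyloxy group does not hold the pseudoaxial position, and silanol elimination may compete at 170 °C. The fallback transposes a ketol by known chemistry, sets out from 3 and returns at 6.
- Heating 3 alone at about 190 °C should give, by a Claisen rearrangement without a stereochemical issue, 2-methyl-2-(prop-2-en-1-yl)cyclohexane-1,3-dione F6.
- Baker's yeast reduction is expected to give (2S,3S)-3-hydroxy-2-methyl-2-(prop-2-en-1-yl)cyclohexan-1-one F7, with the hydroxyl on the allyl face.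
- Evans–Tishchenko reduction (PhCHO, SmI2 cat., THF, −10 °C) delivers hydride from the hemiacetal on the face of that hydroxyl and should give (1S,2R,3S)-3-hydroxy-2-methyl-2-(prop-2-en-1-yl)cyclohexyl benzoate F8, whose new free hydroxyl is trans to the allyl group.
- Silylation (TBSOTf, 2,6-lutidine) gives (1S,2S,3S)-3-[(tert-butyldimethylsilyl)oxy]-2-methyl-2-(prop-2-en-1-yl)cyclohexyl benzoate F9.
- i-Bu2AlH removes the benzoate to give (1S,2S,3S)-3-[(tert-butyldimethylsilyl)oxy]-2-methyl-2-(prop-2-en-1-yl)cyclohexan-1-ol F10.
- Dess–Martin oxidation gives 6.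

**Step 8.** The tertiary cobalt-stabilised cation may lose a proton to the enyne complex faster than it is captured by the hindered neopentyl alcohol, and the ether may re-ionise under the Lewis acid. The fallback builds the ether by carbenoid O–H insertion and sets out from 9. Rh2(OAc)4-catalysed insertion of methyl 2-diazopropanoate should give methyl 2-{[(1S,2R)-2,4-dimethyl-2-(prop-2-en-1-yl)-3-(trifluoromethanesulfonyloxy)cyclohex-3-en-1-yl]oxy}propanoate F11. Enolate methylation (LiN(i-Pr)2, MeI) gives methyl 2-methyl-2-{[(1S,2R)-2,4-dimethyl-2-(prop-2-en-1-yl)-3-(trifluoromethanesulfonyloxy)cyclohex-3-en-1-yl]oxy}propanoate F12. MeNH(OMe)·HCl with i-PrMgCl gives the Weinreb amide N-methoxy-N,2-dimethyl-2-{[(1S,2R)-2,4-dimethyl-2-(prop-2-en-1-yl)-3-(trifluoromethanesulfonyloxy)cyclohex-3-en-1-yl]oxy}propanamide F13, and MeMgBr returns to the route at 14.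

**Step 15.** Oxidative addition and transmetallation at the tetrasubstituted triflate flanked by a quaternary carbon may be slow, so that protodeboronation or β-hydride elimination of the alkyl group competes. The fallback avoids organoboron transmetallation and sets out from 20. Hydroboration–oxidation (9-BBN; NaBO3·4H2O) gives (3R,5aS,9aS)-6-(2-hydroxyethyl)-2,2,5a,7-tetramethyl-2,3,4,5,5a,8,9,9a-octahydro-1-benzoxepin-3-ol F14. Selective iodination of the primary hydroxyl (I2, PPh3, imidazole) gives (3R,5aS,9aS)-6-(2-iodoethyl)-2,2,5a,7-tetramethyl-2,3,4,5,5a,8,9,9a-octahydro-1-benzoxepin-3-ol F15. Nickel-catalysed reductive cross-electrophile coupling of F15 with 17 (NiBr2(dme), 4,4′-di-tert-butyl-2,2′-bipyridine, Zn, DMA) tolerates the ketone and the free hydroxyl and returns to the route at 22.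

## Further compounds

F1 | step 11 | (5S,6R)-2,6-dimethyl-5-[(2-methyl-3-oxobutan-2-yl)oxy]-6-(prop-1-en-1-yl)cyclohex-1-en-1-yl trifluoromethanesulfonate | CC1=C(OS(=O)(=O)C(F)(F)F)[C@](C)(C=CC)[C@@H](OC(C)(C)C(C)=O)CC1
F2 | step 11 | (5S,6R)-6-formyl-2,6-dimethyl-5-[(2-methyl-3-oxobutan-2-yl)oxy]cyclohex-1-en-1-yl trifluoromethanesulfonate | CC1=C(OS(=O)(=O)C(F)(F)F)[C@](C)(C=O)[C@@H](OC(C)(C)C(C)=O)CC1
F3 | step 11 | (5aR,9aS)-2,2,5a,7-tetramethyl-3-oxo-2,3,5a,8,9,9a-hexahydro-1-benzoxepin-6-yl trifluoromethanesulfonate | CC1=C(OS(=O)(=O)C(F)(F)F)[C@]2(C)C=CC(=O)C(C)(C)O[C@H]2CC1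
F4 | step 2 | racemic 2-methyl-3-(prop-2-en-1-yloxy)cyclohex-2-en-1-ol | CC1=C(OCC=C)CCCC1O
F5 | step 2 | (1R)-2-methyl-3-(prop-2-en-1-yloxy)cyclohex-2-en-1-yl acetate | CC1=C(OCC=C)CCC[C@H]1OC(C)=O
F6 | step 4 | 2-methyl-2-(prop-2-en-1-yl)cyclohexane-1,3-dione | CC1(CC=C)C(=O)CCCC1=O
F7 | step 4 | (2S,3S)-3-hydroxy-2-methyl-2-(prop-2-en-1-yl)cyclohexan-1-one | O=C1[C@@](C)(CC=C)[C@@H](O)CCC1
F8 | step 4 | (1S,2R,3S)-3-hydroxy-2-methyl-2-(prop-2-en-1-yl)cyclohexyl benzoate | O[C@@H]1[C@@](C)(CC=C)[C@@H](OC(=O)c2ccccc2)CCC1
F9 | step 4 | (1S,2S,3S)-3-[(tert-butyldimethylsilyl)oxy]-2-methyl-2-(prop-2-en-1-yl)cyclohexyl benzoate | CC(C)(C)[Si](C)(C)O[C@@H]1[C@@](C)(CC=C)[C@@H](OC(=O)c2ccccc2)CCC1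
F10 | step 4 | (1S,2S,3S)-3-[(tert-butyldimethylsilyl)oxy]-2-methyl-2-(prop-2-en-1-yl)cyclohexan-1-ol | CC(C)(C)[Si](C)(C)O[C@@H]1[C@@](C)(CC=C)[C@@H](O)CCC1
F11 | step 8 | methyl 2-{[(1S,2R)-2,4-dimethyl-2-(prop-2-en-1-yl)-3-(trifluoromethanesulfonyloxy)cyclohex-3-en-1-yl]oxy}propanoate | CC1=C(OS(=O)(=O)C(F)(F)F)[C@](C)(CC=C)[C@@H](OC(C)C(=O)OC)CC1
F12 | step 8 | methyl 2-methyl-2-{[(1S,2R)-2,4-dimethyl-2-(prop-2-en-1-yl)-3-(trifluoromethanesulfonyloxy)cyclohex-3-en-1-yl]oxy}propanoate | CC1=C(OS(=O)(=O)C(F)(F)F)[C@](C)(CC=C)[C@@H](OC(C)(C)C(=O)OC)CC1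
F13 | step 8 | N-methoxy-N,2-dimethyl-2-{[(1S,2R)-2,4-dimethyl-2-(prop-2-en-1-yl)-3-(trifluoromethanesulfonyloxy)cyclohex-3-en-1-yl]oxy}propanamide | CC1=C(OS(=O)(=O)C(F)(F)F)[C@](C)(CC=C)[C@@H](OC(C)(C)C(=O)N(C)OC)CC1
F14 | step 15 | (3R,5aS,9aS)-6-(2-hydroxyethyl)-2,2,5a,7-tetramethyl-2,3,4,5,5a,8,9,9a-octahydro-1-benzoxepin-3-ol | CC1=C(CCO)[C@]2(C)CC[C@@H](O)C(C)(C)O[C@H]2CC1
F15 | step 15 | (3R,5aS,9aS)-6-(2-iodoethyl)-2,2,5a,7-tetramethyl-2,3,4,5,5a,8,9,9a-octahydro-1-benzoxepin-3-ol | CC1=C(CCI)[C@]2(C)CC[C@@H](O)C(C)(C)O[C@H]2CC1
A1 | alternative 1 | bis(1-methyl-2-methoxycyclohexa-2,5-diene) bis-amide with both quaternary centres | CC1=C(CCC2=C(C)CC=C(OC)[C@@]2(C)C(=O)N2CCCC2COC)[C@](C)(C(=O)N2CCCC2COC)C(OC)=CC1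
A2 | alternative 1 | C2-symmetric bibenzyl bis(2-methoxybenzamide) of prolinol methyl ether (the structures of A1 and A2 do not show the hand of this auxiliary) | COc1ccc(C)c(CCc2c(C)ccc(OC)c2C(=O)N2CCCC2COC)c1C(=O)N1CCCC1COC
A3 | alternative 2 | tricyclic furanone–cyclobutane–cyclohexane photoadduct | CC(C)(C)[Si](C)(C)O[C@H]1CCC[C@@]23OC(C)(C)C(=O)[C@@H]2C[C@@]13C
A4 | alternative 2 | 5-[(4S)-4-[(tert-butyldimethylsilyl)oxy]-5-methylhex-5-en-1-yl]-2,2-dimethylfuran-3(2H)-one | CC(=C)[C@@H](O[Si](C)(C)C(C)(C)C)CCCC1=CC(=O)C(C)(C)O1
A5 | alternative 3 | ring A/B bicycle with silylated carbinol and benzyloxyethyl side chain | c1ccccc1COCCC1=C(C)CC[C@@H]2OC(C)(C)[C@H](O[Si](C)(C)C(C)(C)C)CC[C@@]12C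
A6 | alternative 3 | eleven-membered cyclic α-acetoxy ether with tetrasubstituted alkene (alkene geometry and two further centres not specified) | CC(=O)OC1CCC(C)C(CCOCc2ccccc2)=C(C)CC[C@@H](O[Si](C)(C)C(C)(C)C)C(C)(C)O1
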